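| flask | G | remark | time |
|---|---|---|---|
| spring | 0.050 M | run made earlier |  |
| dawn | 0.075 M | run made earlier |  |
| flask | 0.10 M |  | 40 min |

| run | time / min | L / % | E / % | G / % |
|---|---|---|---|---|
| spring | 4.00 | 21.6 | 0 | 58.4 |
| spring | 5.00 | 23.4 | 0 | 50.6 |
| spring | 6.00 | 25.9 | 0 | 45.5 |
| spring | 10.0 | 30.4 | 2.5 | 30.0 |
| spring | 12.0 | 32.2 | 0.7 | 24.3 |
| spring | 20.0 | 33.7 | 5.7 | 11.7 |
| spring | 25.0 | 31.8 | 7.7 | 11.2 |
| dawn | 4.00 | 20.1 | 0.1 | 57.7 |
| dawn | 5.00 | 22.4 | 0 | 48.4 |
| dawn | 6.00 | 27.3 | 0 | 43.8 |
| dawn | 10.0 | 31.1 | 2.0 | 29.3 |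
| dawn | 12.0 | 33.0 | 1.8 | 23.1 |
| dawn | 20.0 | 31.7 | 5.6 | 13.2 |
| dawn | 25.0 | 30.0 | 8.9 | 8.1 |

(standard deviation of a reading: 1 percentage point)

- the best time, 40 min at the latest, for L
- the amount of L, in percent of the G charged, at that time
- the first time at which L reaches 23%, in the same percent, in min

- the numbers in the tables scatter by 1 percentage point (one standard deviation)
- a reading or a percentage of E counts all its forms, free or not

**Turned round.** If L in the flask were still climbing at 40 min, [G]/[L] would have to stand above its value at the top of L, so I reckon that value. I treat L as a tank: G feeds it at feed·[G], it drains at drain·[L], and its level tops where the two match.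

**Both ends.** Averaging spring and dawn, L reads 20.9% and G 58.0% at 4.00 min. Taking G's mean over that span as the midpoint between charge and reading gives a feed constant of 0.0660 min⁻¹. From 20.0 min to 25.0 min L falls in both runs, and adding that fall to the feed and dividing by the mean L gives a drain constant of 0.0342 min⁻¹. Drain over feed, the [G]/[L] at which L stands still, is my top ratio, the selectivity factor of a series reaction: 0.519, a reading with the scatter of the runs.

**How far.** The mean [G]/[L] reads 0.727 at 12.0 min, above the top ratio, but 0.381 at 20.0 min and 0.312 at 25.0 min, both below it. Interpolating, I put the top near 16.2 min, and I carry that to the flask as percent curves.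

**The forecast.** It puts the top of L at 17 min, later than my time, with 33.5%, and the level asked at 5 min, and adds: “The flat top makes the peak time uncertain.”

**The flask.** In the flask L tops at 14.6 min with 32.3%, earlier than the forecast, and reaches the level asked at 5.01 min.

    G → L (k = 0.00120 s⁻¹)
    L → Z (k = 6.50 × 10⁻⁴ s⁻¹)
    Z → E (k = 5.50 × 10⁻⁴ s⁻¹)
    Q ⇌ E, rate k4*(cs4 - [E]) while solid is left; crystals form when [E] > cs4 (solubility = 40.0 mM, k = 0.0360 s⁻¹)
    G ⇌ X (K = 1.90, k = 9.60 × 10⁻⁴ s⁻¹)
    2 G → J (k = 0.00200 M⁻¹ s⁻¹)

**Same ratio.** At that top the flask holds G 17.5% and L 32.3%, so [G]/[L] stands at 0.542 where I put 0.519. The same flask read at 25 min holds G 9.11% and L 29.0%, a [G]/[L] of 0.314, below the top ratio, which places it past the top. Its L stands below the highest amount reached up to that time, 32.3%.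

The numbers in the tables come from a simulation for an exercise.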